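In a one-step world substrate would pass into target and target would simply collect. This flask gives target two ways out, forward to over-reaction product and back to substrate, so what stands in it is a balance.

    target → over-reaction product (k1 = 0.021 s⁻¹, Ea1 = 94.0 kJ mol⁻¹)
    substrate + substrate ⇌ target (K2 = 1.3 L mol⁻¹, k2 = 0.012 L mol⁻¹ s⁻¹, Ea2 = 88.0 kJ mol⁻¹, ΔH2 = −30.0 kJ mol⁻¹)
    substrate → decomposition product (k3 = 6.0 × 10⁻⁶ s⁻¹, Ea3 = 129 kJ mol⁻¹)
    (constants at 90 °C)

in all of them: substrate 1.0 M; time 4.0 min

| flask | temperature |
|---|---|
| autumn | 120 °C |
| midnight | 60 °C |
| summer | 90 °C |

- in percentages every species weighs as the substrate in it: one target or over-reaction product counts as two
- for a step with 2 of a species take k times the square, and two of it per event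
- constants are those at 90 °C; use the activation energies and enthalpies for any other temperature

* the best flask by amount of target, in percent of the substrate charged; "all alike" if 1.5 percentage points covers them all (autumn / midnight / summer / all alike)
* amount of target at the end, in percent of the substrate charged, autumn
* amount of target at the end, in percent of the substrate charged, midnight
* amount of target at the end, in percent of the substrate charged, summer

My own reckoning follows the run and leaves decomposition aside. In the first instants [target] is nil, [substrate] is at its charge of 1.0 M, and the making runs unopposed at the making constant times [substrate] squared. As target appears, both exits open. Together they set its life, one over the sum of the over-reaction constant and the back constant, each taken at the flask's temperature. That life is 2.45 s in autumn, 33.1 s in summer and 10.8 min in midnight.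

In the middle of the autumn run, the life is far shorter than the 4.0 min available, so by this reckoning target stops collecting and stays near where making equals leaving, the usual steady state. The making constant times the life gives 0.272 L mol⁻¹ for autumn and 0.397 L mol⁻¹ for summer. This is the holding factor, the [target] at rest per squared [substrate]; a target counts twice in percentages.

Of the target made in autumn, 55.4% leaves forward and the remainder returns, so substrate falls by a second-order law slowed by that share.

For the end, my reckoning puts autumn at 0.0328 M of substrate and so 0.0585% of target. The same steps give summer 0.200 M and 3.17%. In midnight the life is longer than the run, so target is still climbing. With substrate held at its charge the reckoning gives 34.9%, a figure that runs high once [substrate] drops. My best flask is therefore midnight.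

The forecast also names midnight, with 0.07% for autumn, 23.4% for midnight and 5.2% for summer, on the ground that “heat favours losing target”. My midnight figure stands above its figure and my summer figure below.

The simulation gives midnight as best, with autumn at 0.0634%, midnight at 24.3%, below my figure, and summer at 5.01%, above mine.

Autumn's final [substrate], 3.38% of the charge, squared, multiplied by the holding factor and counted twice, gives 0.0621% of target. Midnight's lead over autumn comes in part from what temperature does to the loss of target to over-reaction product: with that effect taken away, autumn minus midnight moves from −24 percentage points to 9.6 points, so autumn stands above midnight. A neighbour of autumn charged with 1.7 M ends with 2.04% of its charge as substrate; the same holding factor gives 0.0385% of target, and the flask stands at 0.0392%.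

(The numbers were drawn at random within sensible limits; the run is a simulation.)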